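## Retrosynthetic overview

1. Locants used below: ring C1 = CH carrying the side chain, C2 = CH–O-angelate, C3/C4 = epoxide CH/C(CH3), C5 = C=O, C6 = CH–OAc; side chain C7 (=CH2), C8 (CH–O-angelate), C9, C10/C11 (epoxide).
2. Target 23 ⇒ side-chain epoxide (Shi epoxidation), both angelates (one double acylation) and ring epoxide (hydroxyl-directed) removed ⇒ hydroxy-enone 19.
3. 19 ⇒ C1–C2 disconnection: intramolecular allylboration of a (Z)-4-oxo-2-enal that is released in the same flask from furan 15 by singlet oxygen; this closes the only carbocycle.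
4. Enabling feature: O–C2–C1–C7=CH2 is a homoallylic alcohol (carbonyl-allylation retron), and with the epoxide taken back to C3=C4 the ring segment C2–C3=C4(CH3)–C5(=O) is the oxidised form of a 3-methylfuran that carries C6 at its 2-position; a furan and a CH2Bpin group thus stand in for the whole oxygenated ring.
5. 15 ⇒ (Z)-iodoalkene 13 (Negishi) ⇒ propargylic alcohol 11 (directed trans-hydroalumination) ⇒ alkyne 8 + aldehyde 9 (asymmetric alkynylation, C6); 8 ⇒ ynone 5 (Noyori reduction, C8); ring order: furan (bought) → cyclohexenone (step 10) → ring epoxide (step 12) → side-chain epoxide (step 14).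

Key step: step 10

Assumption: the zinc complex of (S,S)-ProPhenol is taken to deliver alkynes to the Si face of aryl aldehydes (by analogy with the Re-face alkyne additions of the (R,R)-ligand); both ligand antipodes are commercial, so the other one would be used if the sense is the opposite.

## Route

Step 1
Reactants: 1 4-methylpent-3-enoic acid
Product: 3 N-methoxy-N,4-dimethylpent-3-enamide, via acyl imidazolide 2 (not isolated)
Conditions: CDI, CH2Cl2, rt; then MeNH(OMe)·HCl, rt
Reagents that add atoms: 1,1'-carbonyldiimidazole O=C(n1ccnc1)n1ccnc1 (imidazolyl group of 2 only); N,O-dimethylhydroxylamine hydrochloride CNOC.Cl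
Why: CDI converts the acid into acyl imidazolide 2, which is aminolysed by the hydroxylamine (Weinreb amide formation) under neutral conditions that leave the β,γ-alkene in place; no stereocenter is formed.

Step 2
Reactants: 3 N-methoxy-N,4-dimethylpent-3-enamide
Product: 5 6-methyl-1-(trimethylsilyl)hept-5-en-1-yn-3-one, via lithium hemiaminal chelate 4 (not isolated)
Conditions: Me3SiC≡CH, n-BuLi, THF, −78 °C; then 3, −78 to 0 °C; aq NH4Cl
Reagents that add atoms: (trimethylsilyl)acetylene C#C[Si](C)(C)C; n-butyllithium [Li]CCCC (lithium of 4 only)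
Why: Weinreb ketone synthesis, in which the lithium acetylide adds once because the five-membered N-methoxy chelate 4 persists until the quench, so that neither over-addition nor base-induced conjugation of the β,γ-unsaturated ynone can occur.

Step 3
Reactants: 5 6-methyl-1-(trimethylsilyl)hept-5-en-1-yn-3-one
Product: 6 (3R)-6-methyl-1-(trimethylsilyl)hept-5-en-1-yn-3-ol
Conditions: Ru[(R,R)-TsNCH(Ph)CH(Ph)NH](p-cymene) (1 mol %), i-PrOH, rt
Reagents that add atoms: none
Why: Noyori asymmetric transfer hydrogenation of an α,β-acetylenic ketone through the six-membered Ru–H/N–H transition state, in which the alkyne takes the place of the aryl group of aryl ketones, so that the (R,R)-complex should deliver hydride to give the (R)-carbinol at C8 while the base-free amido catalyst leaves the skipped enone system unconjugated.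

Step 4
Reactants: 6 (3R)-6-methyl-1-(trimethylsilyl)hept-5-en-1-yn-3-ol
Product: 7 (3R)-3-[(tert-butyldimethylsilyl)oxy]-6-methyl-1-(trimethylsilyl)hept-5-en-1-yne
Conditions: TBSCl, imidazole, DMF, rt
Reagents that add atoms: tert-butyldimethylsilyl chloride CC(C)(C)[Si](C)(C)Cl
Why: Imidazole-promoted silylation of the secondary propargylic alcohol gives the TBS ether that masks the C8 oxygen during hydroalumination and cyclisation without touching the stereocenter.

Step 5
Reactants: 7 (3R)-3-[(tert-butyldimethylsilyl)oxy]-6-methyl-1-(trimethylsilyl)hept-5-en-1-yne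
Product: 8 (3R)-3-[(tert-butyldimethylsilyl)oxy]-6-methylhept-5-en-1-yne
Conditions: K2CO3 (cat.), MeOH, rt
Reagents that add atoms: none
Why: Methoxide-catalysed protodesilylation cleaves the C(sp)–Si bond selectively, since the alkynyl anion is a far better leaving group from silicon than the secondary alkoxide of the TBS ether.

Step 6
Reactants: 8 (3R)-3-[(tert-butyldimethylsilyl)oxy]-6-methylhept-5-en-1-yne; 9 3-methylfuran-2-carbaldehyde
Product: 11 (1S,4R)-4-[(tert-butyldimethylsilyl)oxy]-7-methyl-1-(3-methylfuran-2-yl)oct-6-en-2-yn-1-ol, via alkynyl(methyl)zinc 10 (not isolated)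
Conditions: Me2Zn, (S,S)-ProPhenol (20 mol %), Ph3P=O (40 mol %), toluene, 0–4 °C (8 in 1.5-fold excess, recovered); aq NH4Cl
Reagents that add atoms: dimethylzinc C[Zn]C (methylzinc group of 10 only)
Why: Trost zinc–ProPhenol asymmetric alkynylation, in which alkynylzinc 10 is transferred inside the chiral dinuclear zinc pocket to the Si face of the heteroaryl aldehyde, so that the new carbinol center C6 is set as S by the catalyst and not by the remote C8 center.

Step 7
Reactants: 11 (1S,4R)-4-[(tert-butyldimethylsilyl)oxy]-7-methyl-1-(3-methylfuran-2-yl)oct-6-en-2-yn-1-ol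
Product: 13 (1S,2Z,4R)-4-[(tert-butyldimethylsilyl)oxy]-3-iodo-7-methyl-1-(3-methylfuran-2-yl)octa-2,6-dien-1-ol, via cyclic alkenylalanate 12 (not isolated)
Conditions: NaAlH2(OCH2CH2OMe)2, THF, 0 °C; EtOAc; then I2, THF, −78 °C
Reagents that add atoms: sodium bis(2-methoxyethoxy)aluminium dihydride [Na+].[AlH2-](OCCOC)OCCOC (aluminate of 12 only); iodine II
Why: Alkoxide-directed trans-hydroalumination of the propargylic alcohol places hydride on C1 and aluminium on C7 in the five-membered alanate 12, and iodinolysis with retention then gives the Z-iodoalkene regio- and stereospecifically, the β-silyloxy alanate being kept at or below 0 °C so that it does not eliminate to an allene.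

Step 8
Reactants: 13 (1S,2Z,4R)-4-[(tert-butyldimethylsilyl)oxy]-3-iodo-7-methyl-1-(3-methylfuran-2-yl)octa-2,6-dien-1-ol
Product: 14 (1S,2Z,4R)-4-[(tert-butyldimethylsilyl)oxy]-3-iodo-7-methyl-1-(3-methylfuran-2-yl)octa-2,6-dien-1-yl acetate
Conditions: Ac2O, Et3N, DMAP (cat.), CH2Cl2, 0 °C
Reagents that add atoms: acetic anhydride CC(=O)OC(C)=O
Why: DMAP-catalysed acetylation of the secondary alcohol under amine buffering installs the C6 acetate of the target with retention and avoids ionisation of the furyl allylic carbinol.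

Step 9
Reactants: 14 (1S,2Z,4R)-4-[(tert-butyldimethylsilyl)oxy]-3-iodo-7-methyl-1-(3-methylfuran-2-yl)octa-2,6-dien-1-yl acetate
Product: 15 (1S,2E,4R)-4-[(tert-butyldimethylsilyl)oxy]-7-methyl-1-(3-methylfuran-2-yl)-3-[(4,4,5,5-tetramethyl-1,3,2-dioxaborolan-2-yl)methyl]octa-2,6-dien-1-yl acetate (CH2Bpin cis to C6)
Conditions: ICH2Bpin, Zn (activated), THF, rt; then 14, Pd(PPh3)4 (5 mol %), THF, rt
Reagents that add atoms: 2-(iodomethyl)-4,4,5,5-tetramethyl-1,3,2-dioxaborolane ICB1OC(C)(C)C(C)(C)O1
Why: Negishi coupling of the alkenyl iodide with Knochel's (pinacolatoboryl)methylzinc iodide proceeds with retention of the alkene geometry and so places CH2Bpin cis to C6, oxidative addition of zerovalent palladium to the C–I bond at room temperature being much faster than ionisation of the hindered allylic acetate.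

Step 10
Reactants: 15 (1S,2E,4R)-4-[(tert-butyldimethylsilyl)oxy]-7-methyl-1-(3-methylfuran-2-yl)-3-[(4,4,5,5-tetramethyl-1,3,2-dioxaborolan-2-yl)methyl]octa-2,6-dien-1-yl acetate
Product: 19 (1S,5R,6R)-6-[(3R)-3-[(tert-butyldimethylsilyl)oxy]-6-methylhepta-1,5-dien-2-yl]-5-hydroxy-3-methyl-2-oxocyclohex-3-en-1-yl acetate, via furan endoperoxide 16 (not isolated), via keto-enal 17 (not isolated), via borate ester 18 (not isolated)
Conditions: O2, methylene blue (cat.), visible light, CH2Cl2, −78 °C; then Me2S, −78 °C to rt, 12 h; aq NaH2PO4/Na2HPO4 (pH 7)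
Reagents that add atoms: oxygen O=O
Why: Singlet oxygen adds [4+2] across the 2,3-dialkylfuran and Me2S reduces endoperoxide 16 to the (Z)-4-oxo-2-enal 17, whose Z-alkene C3=C4 holds the aldehyde carbon C2 within reach of the allylboronate. The aldehyde is then trapped by the γ-carbon C1 of the allylboronate through a chair-like six-membered B–O–C2–C1–C7–CH2 (Zimmerman–Traxler) transition state, which forms the C1–C2 bond, the C2 oxygen stereocenter (as borate 18) and the exocyclic C7=CH2 in one event; the closest known reactions are the intramolecular allylborations of ω-oxo allylboronates (Hoffmann) and the photooxygenation/ring-closure cascades of furans. The cyclohexenone ring closes in a 6-exo-trig mode with respect to the aldehyde C=O, through a cis-fused bicyclic transition state. C2 relative to C1 is fixed by the alkene geometry, since C6 is cis to CH2B and therefore axial on the chair, which brings the C2–O and C1–C7 bonds out cis; C1 relative to C6 is fixed by allylic 1,3-strain, which keeps C6–H in the plane of C1=C7 so that the aldehyde, tethered through C5, attacks the face anti to the acetoxy group and the acetate ends trans to the C7 branch. The step needs furan over alkene oxidation (secured by the large rate gap between the [4+2] addition and the ene reaction of the prenyl or allylboronate alkenes at −78 °C), retention of the Z-enedione geometry (secured by the absence of acid or amine and by the fast in situ ring closure) and aldehyde over ketone selectivity (attack on the C5 ketone could only give a three-membered ring).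

Step 11
Reactants: 19 (1S,5R,6R)-6-[(3R)-3-[(tert-butyldimethylsilyl)oxy]-6-methylhepta-1,5-dien-2-yl]-5-hydroxy-3-methyl-2-oxocyclohex-3-en-1-yl acetate
Product: 20 (1S,5R,6R)-5-hydroxy-6-[(3R)-3-hydroxy-6-methylhepta-1,5-dien-2-yl]-3-methyl-2-oxocyclohex-3-en-1-yl acetate
Conditions: HF·pyridine, pyridine, THF, 0 °C to rt
Reagents that add atoms: none
Why: Pyridine-buffered HF·pyridine cleaves the secondary TBS ether by fluoride attack at silicon without affecting the acetate, the enone or the prenyl group, and is placed before any acid-sensitive epoxide exists.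

Step 12
Reactants: 20 (1S,5R,6R)-5-hydroxy-6-[(3R)-3-hydroxy-6-methylhepta-1,5-dien-2-yl]-3-methyl-2-oxocyclohex-3-en-1-yl acetate
Product: 21 (1S,3S,4R,5S,6S)-5-hydroxy-4-[(3R)-3-hydroxy-6-methylhepta-1,5-dien-2-yl]-1-methyl-2-oxo-7-oxabicyclo[4.1.0]heptan-3-yl acetate
Conditions: t-BuOOH (in decane), DBU, CH2Cl2, 0 °C
Reagents that add atoms: tert-butyl hydroperoxide CC(C)(C)OO
Why: Hydroxyl-directed Weitz–Scheffer epoxidation, in which tert-butyl peroxide anion hydrogen-bonded to the pseudoaxial C2 hydroxyl adds to C3 of the enone from the face of that hydroxyl and the resulting enolate closes the oxirane, sets C3 and C4 cis to the C2 oxygen, while the non-nucleophilic amidine base spares the acetate.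

Step 13
Reactants: 21 (1S,3S,4R,5S,6S)-5-hydroxy-4-[(3R)-3-hydroxy-6-methylhepta-1,5-dien-2-yl]-1-methyl-2-oxo-7-oxabicyclo[4.1.0]heptan-3-yl acetate
Product: 22 (1S,3S,4R,5S,6S)-3-acetoxy-1-methyl-4-[(3R)-6-methyl-3-[(2Z)-2-methylbut-2-enoyloxy]hepta-1,5-dien-2-yl]-2-oxo-7-oxabicyclo[4.1.0]heptan-5-yl (2Z)-2-methylbut-2-enoate
Conditions: angelic acid, 2,4,6-trichlorobenzoyl chloride, Et3N, toluene, rt; then 21, toluene, 75 °C
Reagents that add atoms: angelic acid C/C=C(/C)C(=O)O
Why: Yamaguchi-type esterification with the preformed angelic 2,4,6-trichlorobenzoic mixed anhydride and without DMAP acylates both secondary alcohols under conditions known to avoid the Z-to-E isomerisation of angelate to tiglate, and no stereocenter is affected.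

Step 14
Reactants: 22 (1S,3S,4R,5S,6S)-3-acetoxy-1-methyl-4-[(3R)-6-methyl-3-[(2Z)-2-methylbut-2-enoyloxy]hepta-1,5-dien-2-yl]-2-oxo-7-oxabicyclo[4.1.0]heptan-5-yl (2Z)-2-methylbut-2-enoate
Product: 23 (1S,3S,4R,5S,6S)-3-acetoxy-4-[(3R)-4-[(2S)-3,3-dimethyloxiran-2-yl]-3-[(2Z)-2-methylbut-2-enoyloxy]but-1-en-2-yl]-1-methyl-2-oxo-7-oxabicyclo[4.1.0]heptan-5-yl (2Z)-2-methylbut-2-enoate (target)
Conditions: L-fructose-derived Shi ketone (antipode of the usual catalyst, 0.5 equiv), KHSO5, K2CO3, Bu4NHSO4, MeCN–CH2(OMe)2–aq Na2B4O7, pH about 9, 0 °C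
Reagents that add atoms: potassium peroxymonosulfate [K+].[O-]S(=O)(=O)OO
Why: Shi asymmetric epoxidation, in which the dioxirane of the L-fructose-derived ketone (the antipode of the usual D-fructose-derived catalyst) reacts through the spiro transition state only with the electron-rich trisubstituted prenyl alkene and should set C10 as S under catalyst control, the conjugated angelates and the hindered electron-poor 1,1-disubstituted alkene being unreactive towards the dioxirane.

## Compound list

1 | 4-methylpent-3-enoic acid | CC(C)=CCC(=O)O | starting material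
2 | 1-(imidazol-1-yl)-4-methylpent-3-en-1-one (acyl imidazolide) | CC(C)=CCC(=O)n1ccnc1 | intermediate
3 | N-methoxy-N,4-dimethylpent-3-enamide | CC(C)=CCC(=O)N(C)OC | intermediate
4 | lithium alkoxide of the tetrahedral adduct of 3 and the acetylide (N-methoxy chelate; new center not defined) | CC(C)=CCC(O[Li])(C#C[Si](C)(C)C)N(C)OC | intermediate
5 | 6-methyl-1-(trimethylsilyl)hept-5-en-1-yn-3-one | CC(C)=CCC(=O)C#C[Si](C)(C)C | intermediate
6 | (3R)-6-methyl-1-(trimethylsilyl)hept-5-en-1-yn-3-ol | C[Si](C)(C)C#C[C@@H](CC=C(C)C)O | intermediate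
7 | (3R)-3-[(tert-butyldimethylsilyl)oxy]-6-methyl-1-(trimethylsilyl)hept-5-en-1-yne | C[Si](C)(C)C#C[C@@H](CC=C(C)C)O[Si](C)(C)C(C)(C)C | intermediate
8 | (3R)-3-[(tert-butyldimethylsilyl)oxy]-6-methylhept-5-en-1-yne | C#C[C@@H](CC=C(C)C)O[Si](C)(C)C(C)(C)C | intermediate
9 | 3-methylfuran-2-carbaldehyde | Cc1ccoc1C=O | starting material
10 | methylzinc acetylide of 8 | C[Zn]C#C[C@@H](CC=C(C)C)O[Si](C)(C)C(C)(C)C | intermediate
11 | (1S,4R)-4-[(tert-butyldimethylsilyl)oxy]-7-methyl-1-(3-methylfuran-2-yl)oct-6-en-2-yn-1-ol | Cc1ccoc1[C@@H](O)C#C[C@@H](CC=C(C)C)O[Si](C)(C)C(C)(C)C | intermediate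
12 | sodium five-membered oxa-alanate (Al bonded to the C6 oxygen, to C7 and to two 2-methoxyethoxy groups; C6 S, C8 R) | [Na+].COCCO[Al-]1(OCCOC)O[C@H](c2occc2C)C=C1[C@@H](CC=C(C)C)O[Si](C)(C)C(C)(C)C | intermediate
13 | (1S,2Z,4R)-4-[(tert-butyldimethylsilyl)oxy]-3-iodo-7-methyl-1-(3-methylfuran-2-yl)octa-2,6-dien-1-ol | Cc1ccoc1[C@@H](O)/C=C(\I)[C@@H](CC=C(C)C)O[Si](C)(C)C(C)(C)C | intermediate
14 | (1S,2Z,4R)-4-[(tert-butyldimethylsilyl)oxy]-3-iodo-7-methyl-1-(3-methylfuran-2-yl)octa-2,6-dien-1-yl acetate | Cc1ccoc1[C@@H](OC(C)=O)/C=C(\I)[C@@H](CC=C(C)C)O[Si](C)(C)C(C)(C)C | intermediate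
15 | (1S,2E,4R)-4-[(tert-butyldimethylsilyl)oxy]-7-methyl-1-(3-methylfuran-2-yl)-3-[(4,4,5,5-tetramethyl-1,3,2-dioxaborolan-2-yl)methyl]octa-2,6-dien-1-yl acetate (CH2Bpin cis to C6) | Cc1ccoc1[C@@H](OC(C)=O)/C=C(\CB1OC(C)(C)C(C)(C)O1)[C@@H](CC=C(C)C)O[Si](C)(C)C(C)(C)C | intermediate
16 | furan endoperoxide of 15 (6-methyl-2,3,7-trioxabicyclo[2.2.1]hept-5-en-1-yl in place of the furyl group; bridgeheads formed from either face and not defined) | CC1=CC2OOC1(O2)[C@@H](OC(C)=O)/C=C(\CB1OC(C)(C)C(C)(C)O1)[C@@H](CC=C(C)C)O[Si](C)(C)C(C)(C)C | intermediate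
17 | (1S,2E,4R)-4-[(tert-butyldimethylsilyl)oxy]-7-methyl-1-[(2Z)-2-methyl-4-oxobut-2-enoyl]-3-[(4,4,5,5-tetramethyl-1,3,2-dioxaborolan-2-yl)methyl]octa-2,6-dien-1-yl acetate | O=C/C=C(C)\C(=O)[C@@H](OC(C)=O)/C=C(\CB1OC(C)(C)C(C)(C)O1)[C@@H](CC=C(C)C)O[Si](C)(C)C(C)(C)C | intermediate
18 | pinacol borate ester of 19 at the C2 oxygen | C=C([C@@H]1[C@H](OB2OC(C)(C)C(C)(C)O2)C=C(C)C(=O)[C@H]1OC(C)=O)[C@@H](CC=C(C)C)O[Si](C)(C)C(C)(C)C | intermediate
19 | (1S,5R,6R)-6-[(3R)-3-[(tert-butyldimethylsilyl)oxy]-6-methylhepta-1,5-dien-2-yl]-5-hydroxy-3-methyl-2-oxocyclohex-3-en-1-yl acetate | C=C([C@@H]1[C@H](O)C=C(C)C(=O)[C@H]1OC(C)=O)[C@@H](CC=C(C)C)O[Si](C)(C)C(C)(C)C | intermediate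
20 | (1S,5R,6R)-5-hydroxy-6-[(3R)-3-hydroxy-6-methylhepta-1,5-dien-2-yl]-3-methyl-2-oxocyclohex-3-en-1-yl acetate | C=C([C@@H]1[C@H](O)C=C(C)C(=O)[C@H]1OC(C)=O)[C@@H](CC=C(C)C)O | intermediate
21 | (1S,3S,4R,5S,6S)-5-hydroxy-4-[(3R)-3-hydroxy-6-methylhepta-1,5-dien-2-yl]-1-methyl-2-oxo-7-oxabicyclo[4.1.0]heptan-3-yl acetate | C=C([C@@H]1[C@H](O)[C@@H]2O[C@]2(C)C(=O)[C@H]1OC(C)=O)[C@@H](CC=C(C)C)O | intermediate
22 | (1S,3S,4R,5S,6S)-3-acetoxy-1-methyl-4-[(3R)-6-methyl-3-[(2Z)-2-methylbut-2-enoyloxy]hepta-1,5-dien-2-yl]-2-oxo-7-oxabicyclo[4.1.0]heptan-5-yl (2Z)-2-methylbut-2-enoate | C=C([C@@H]1[C@H](OC(=O)/C(C)=C\C)[C@@H]2O[C@]2(C)C(=O)[C@H]1OC(C)=O)[C@@H](CC=C(C)C)OC(=O)/C(C)=C\C | intermediate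
23 | (1S,3S,4R,5S,6S)-3-acetoxy-4-[(3R)-4-[(2S)-3,3-dimethyloxiran-2-yl]-3-[(2Z)-2-methylbut-2-enoyloxy]but-1-en-2-yl]-1-methyl-2-oxo-7-oxabicyclo[4.1.0]heptan-5-yl (2Z)-2-methylbut-2-enoate | C=C([C@@H]1[C@H](OC(=O)/C(C)=C\C)[C@@H]2O[C@]2(C)C(=O)[C@H]1OC(C)=O)[C@@H](C[C@@H]1OC1(C)C)OC(=O)/C(C)=C\C | target

## Step count and risks

Total step count: 14. Longest linear sequence: 14 steps (1 to 23); aldehyde 9 enters at step 6.

Steps most likely to fail:

Step 10. The ring closure may fail through Z-to-E isomerisation of the enedione before the allylboration, through oxidation of the prenyl or allylboronate alkene by singlet oxygen, or through a sluggish allylboration. The fallback changes the allyl nucleophile and separates the two events. Setting out from 14, a Negishi coupling with Me3SiCH2ZnCl (Pd(PPh3)4, THF) would give the allylsilane (1S,2Z,4R)-4-[(tert-butyldimethylsilyl)oxy]-7-methyl-1-(3-methylfuran-2-yl)-3-[(trimethylsilyl)methyl]octa-2,6-dien-1-yl acetate F1. Photooxygenation and Me2S reduction of F1 would give the keto-enal allylsilane F2, which is isolated cold and closed by an intramolecular Hosomi–Sakurai reaction (BF3·OEt2, CH2Cl2, −78 °C). The same allylic 1,3-strain should govern the C1/C6 relationship and a synclinal transition state the C1/C2 relationship. The fallback comes back to the route at 19.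

Step 12. The epoxidation may fail through poor facial selectivity of the peroxide addition or through loss of the acetate under the basic conditions. The fallback delivers the oxygen electrophilically from a C5 carbinol. Setting out from 20, the double angeloylation of step 13 would give the enone bis-angelate F3. Luche reduction (NaBH4, CeCl3·7H2O, MeOH, −78 °C; axial hydride delivery) should give the allylic alcohol with the C5 hydroxyl cis to the C2 angelate F4. Epoxidation with VO(acac)2/t-BuOOH should then give the syn epoxy alcohol F5, and Dess–Martin oxidation of the C5 carbinol comes back to the route at 22.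

Step 13. The acylation may fail through Z-to-E isomerisation of the angelate or through incomplete acylation of the hindered C2 hydroxyl next to the epoxide. The fallback builds the angelate double bonds on the ester. Setting out from 21, DCC/DMAP acylation with 2-[bis(2,2,2-trifluoroethoxy)phosphoryl]propanoic acid would give the bis-phosphonate diester F6. A Z-selective Still–Gennari olefination of F6 with acetaldehyde (KN(SiMe3)2, 18-crown-6, THF, −78 °C) comes back to the route at 22.

Further compounds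
F1 | step 10 | (1S,2Z,4R)-4-[(tert-butyldimethylsilyl)oxy]-7-methyl-1-(3-methylfuran-2-yl)-3-[(trimethylsilyl)methyl]octa-2,6-dien-1-yl acetate | Cc1ccoc1[C@@H](OC(C)=O)/C=C(\C[Si](C)(C)C)[C@@H](CC=C(C)C)O[Si](C)(C)C(C)(C)C
F2 | step 10 | (1S,2Z,4R)-4-[(tert-butyldimethylsilyl)oxy]-7-methyl-1-[(2Z)-2-methyl-4-oxobut-2-enoyl]-3-[(trimethylsilyl)methyl]octa-2,6-dien-1-yl acetate | O=C/C=C(C)\C(=O)[C@@H](OC(C)=O)/C=C(\C[Si](C)(C)C)[C@@H](CC=C(C)C)O[Si](C)(C)C(C)(C)C
F3 | step 12 | bis-angelate of diol 20 (both hydroxyls esterified, stereocenters as in 20) | C=C([C@@H]1[C@H](OC(=O)/C(C)=C\C)C=C(C)C(=O)[C@H]1OC(C)=O)[C@@H](CC=C(C)C)OC(=O)/C(C)=C\C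
F4 | step 12 | C5 allylic alcohol from 1,2-reduction of F3 (C5 hydroxyl cis to the C2 angelate, trans to the C6 acetate) | C=C([C@@H]1[C@H](OC(=O)/C(C)=C\C)C=C(C)[C@H](O)[C@H]1OC(C)=O)[C@@H](CC=C(C)C)OC(=O)/C(C)=C\C
F5 | step 12 | C3–C4 epoxide of F4 (oxirane cis to the C5 hydroxyl and to the C2 angelate) | C=C([C@@H]1[C@H](OC(=O)/C(C)=C\C)[C@@H]2O[C@]2(C)[C@H](O)[C@H]1OC(C)=O)[C@@H](CC=C(C)C)OC(=O)/C(C)=C\C
F6 | step 13 | bis{2-[bis(2,2,2-trifluoroethoxy)phosphoryl]propanoate} of diol 21 (phosphonate-bearing carbons not defined, other stereocenters as in 21) | C=C([C@@H]1[C@H](OC(=O)C(C)P(=O)(OCC(F)(F)F)OCC(F)(F)F)[C@@H]2O[C@]2(C)C(=O)[C@H]1OC(C)=O)[C@@H](CC=C(C)C)OC(=O)C(C)P(=O)(OCC(F)(F)F)OCC(F)(F)F
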